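**Strategy**

Germacranolide numbering is used (C1 ketone, C10 acetoxy carbon, C14 its methyl). The ten-membered ring is closed between C1 and C10: the α-acetoxy ketone C1(=O)–C10(CH3)(OAc) is read as an oxidised 2-methylene carbinol, so an intramolecular Nozaki–Hiyama–Kishi addition of a C10 alkenyl bromide to a C1 aldehyde forges the carbocycle on a seco chain that already carries the trans-4,5-epoxide, the butenolide and O8. The step leaves the exocyclic C10=C14 alkene 1,3 to O8; a temporary cyclic carbonate grown from the C8 Boc group then delivers O10 cis to O8, and oxidation of C1 completes the ketol.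

Key step: step 13

Locants and abbreviations: C4/C5 epoxide carbons, C6 lactone carbinol, C7=C11 butenolide alkene, C8 angelate carbinol, C12 lactone carbonyl, C13 acetoxymethyl carbon, C15 methyl on C4; TBS = tert-butyldimethylsilyl, TBDPS = tert-butyldiphenylsilyl, Boc = tert-butoxycarbonyl, Ang = (2Z)-2-methylbut-2-enoyl.

Assumption: (S,S)-ProPhenol (step 3) and the (S,S)-bis-sulfonamide allylborane (step 9) are taken to add to the si face of their aldehydes; if a reagent shows the opposite sense, its enantiomer is used.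

**Route**

Step 1
Reactants: 1 tert-butyldimethyl(pent-4-yn-1-yloxy)silane
Product: 4 (2E)-6-(TBSO)-3-methylhex-2-en-1-ol, via alkenyldimethylalane 2 (not isolated), via lithium alkenylalanate 3 (not isolated)
Conditions: Me3Al, Cp2ZrCl2 (cat.), CH2Cl2, 0 °C to rt; then n-BuLi, THF, −78 °C; (CH2O)n, −78 °C to rt
Reagents that add atoms: trimethylaluminium C[Al](C)C; formaldehyde (as paraformaldehyde) C=O
Why: Zirconium-catalysed carboalumination adds methyl and aluminium syn across the terminal alkyne with aluminium at the terminus, and the derived alanate is hydroxymethylated with retention, which fixes the E C4=C5 alkene (C15 methyl cis to C6).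

Step 2
Reactants: 4 (2E)-6-(TBSO)-3-methylhex-2-en-1-ol
Product: 5 (2E)-6-(TBSO)-3-methylhex-2-enal
Conditions: MnO2, CH2Cl2, rt
Reagents that add atoms: none
Why: Activated MnO2 oxidises the allylic alcohol chemoselectively to the enal without touching the silyl ether or the alkene geometry.

Step 3
Reactants: 5 (2E)-6-(TBSO)-3-methylhex-2-enal; 6 tert-butyldiphenyl(prop-2-yn-1-yloxy)silane
Product: 8 (4R,5E)-9-(TBSO)-1-(TBDPSO)-6-methylnon-5-en-2-yn-4-ol, via alkynylmethylzinc 7 (not isolated)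
Conditions: Me2Zn, (S,S)-ProPhenol (cat.), Ph3PO (cat.), toluene, 4 °C
Reagents that add atoms: none
Why: Catalytic asymmetric alkynylation of an enal: the alkynylzinc 7 is delivered inside the dinuclear zinc–ProPhenol pocket to the si face of the aldehyde and sets C6 (4R in 8).

Step 4
Reactants: 8 (4R,5E)-9-(TBSO)-1-(TBDPSO)-6-methylnon-5-en-2-yn-4-ol
Product: 10 (2Z,4R,5E)-9-(TBSO)-1-(TBDPSO)-3-ethenyl-2-iodo-6-methylnona-2,5-dien-4-ol, via magnesium chelate 9 (not isolated)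
Conditions: CH2=CHMgCl (excess), THF/toluene, 65 °C; then I2, −78 °C to 0 °C
Reagents that add atoms: vinylmagnesium chloride C=C[Mg]Cl; iodine II
Why: Alkoxide-directed anti-carbomagnesiation of the propargylic alcohol puts the vinyl group on C7 and magnesium on C11 inside a five-membered chelate, so iodinolysis with retention should give the tetrasubstituted Z-iodoalkene with iodine cis to the C6 carbinol.

Step 5
Reactants: 10 (2Z,4R,5E)-9-(TBSO)-1-(TBDPSO)-3-ethenyl-2-iodo-6-methylnona-2,5-dien-4-ol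
Product: 11 (1S,2Z)-4-(TBDPSO)-2-ethenyl-3-iodo-1-[(2R,3R)-3-methyl-3-(3-TBSO-propyl)oxiran-2-yl]but-2-en-1-ol
Conditions: mCPBA, NaHCO3, CH2Cl2, 0 °C
Reagents that add atoms: mCPBA OOC(=O)c1cccc(Cl)c1
Why: Hydroxyl-directed peracid epoxidation of the only electron-rich alkene (the iodo-diene is deactivated): 1,3-allylic strain with the cis C15 methyl holds H6 in the alkene plane and the hydrogen-bonded peracid attacks syn to OH, which should give the threo epoxy alcohol and so sets C4 and C5 from C6.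

Step 6
Reactants: 11 (1S,2Z)-4-(TBDPSO)-2-ethenyl-3-iodo-1-[(2R,3R)-3-methyl-3-(3-TBSO-propyl)oxiran-2-yl]but-2-en-1-ol
Product: 12 (5S)-3-(TBDPSO-methyl)-4-ethenyl-5-[(2R,3R)-3-methyl-3-(3-TBSO-propyl)oxiran-2-yl]furan-2(5H)-one
Conditions: CO (1 atm), Pd(PPh3)4 (cat.), iPr2NEt, THF, 45 °C
Reagents that add atoms: carbon monoxide [C-]#[O+]
Why: Palladium-catalysed carbonylative lactonisation: oxidative addition of zerovalent palladium into the C11–I bond, CO insertion and capture of the acylpalladium by the cis C6 hydroxyl close the butenolide with retention at C6.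

Step 7
Reactants: 12 (5S)-3-(TBDPSO-methyl)-4-ethenyl-5-[(2R,3R)-3-methyl-3-(3-TBSO-propyl)oxiran-2-yl]furan-2(5H)-one
Product: 14 (2S)-4-(TBDPSO-methyl)-2-[(2R,3R)-3-methyl-3-(3-TBSO-propyl)oxiran-2-yl]-5-oxo-2,5-dihydrofuran-3-carbaldehyde, via ozonide 13 (not isolated)
Conditions: O3, CH2Cl2, −78 °C (indicator end-point); then PPh3, −78 °C to rt
Reagents that add atoms: ozone [O-][O+]=O
Why: Ozonolysis with reductive work-up cleaves the terminal vinyl group, the only alkene not deactivated by the lactone carbonyl, to the C8 aldehyde under neutral conditions that avoid enolisation at C6.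

Step 8
Reactants: 15 2,3-dibromoprop-1-ene
Product: 17 tributyl(2-bromoprop-2-en-1-yl)stannane, via allylzinc bromide 16 (not isolated)
Conditions: Zn dust, Bu3SnCl, THF/sat. aq. NH4Cl, rt
Reagents that add atoms: tributyltin chloride CCCC[Sn](Cl)(CCCC)CCCC
Why: Barbier-type stannylation: zinc inserts only into the allylic C–Br bond and the allylzinc 16 is trapped by Bu3SnCl, the vinylic bromide being inert.

Step 9
Reactants: 14 (2S)-4-(TBDPSO-methyl)-2-[(2R,3R)-3-methyl-3-(3-TBSO-propyl)oxiran-2-yl]-5-oxo-2,5-dihydrofuran-3-carbaldehyde; 17 tributyl(2-bromoprop-2-en-1-yl)stannane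
Product: 19 (5S)-4-[(1S)-3-bromo-1-hydroxybut-3-en-1-yl]-3-(TBDPSO-methyl)-5-[(2R,3R)-3-methyl-3-(3-TBSO-propyl)oxiran-2-yl]furan-2(5H)-one, via allyldiazaborolidine 18 (not isolated)
Conditions: (S,S)-N,N'-ditosyl-1,2-diphenylethane-1,2-diamine, BBr3, CH2Cl2, 0 °C to rt, volatiles removed; 17, CH2Cl2, rt; then 14, −78 °C
Reagents that add atoms: none
Why: Reagent-controlled asymmetric 2-bromoallylation: tin-to-boron exchange gives the chiral allylborane 18, which adds to the aldehyde through a chair six-membered transition state on the si face and sets C8 (8S).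

Step 10
Reactants: 19 (5S)-4-[(1S)-3-bromo-1-hydroxybut-3-en-1-yl]-3-(TBDPSO-methyl)-5-[(2R,3R)-3-methyl-3-(3-TBSO-propyl)oxiran-2-yl]furan-2(5H)-one
Product: 20 tert-butyl (1S)-3-bromo-1-{(2S)-4-(TBDPSO-methyl)-2-[(2R,3R)-3-methyl-3-(3-TBSO-propyl)oxiran-2-yl]-5-oxo-2,5-dihydrofuran-3-yl}but-3-en-1-yl carbonate
Conditions: Boc2O, DMAP (cat.), MeCN, rt
Reagents that add atoms: di-tert-butyl dicarbonate CC(C)(C)OC(=O)OC(=O)OC(C)(C)C
Why: DMAP-catalysed acylation of the only free hydroxyl installs the carbonate that protects O8 and later serves as the tether.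

Step 11
Reactants: 20 the C8 tert-butyl carbonate with C1–OTBS
Product: 21 the corresponding primary alcohol (C1–OH; C8–OBoc, C13–OTBDPS and C10 bromide unchanged)
Conditions: Et3N·3HF, THF/MeCN, rt
Reagents that add atoms: none
Why: The near-neutral fluoride source removes the primary TBS ether much faster than the TBDPS ether and should not open the epoxide or cleave the carbonate.

Step 12
Reactants: 21 primary alcohol (C1–OH)
Product: 22 seco aldehyde (C1 aldehyde; C10 alkenyl bromide; C8–OBoc; C13–OTBDPS; 4R,5R,6S,8S)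
Conditions: Dess–Martin periodinane, NaHCO3, CH2Cl2, 0 °C to rt
Reagents that add atoms: none
Why: Buffered Dess–Martin oxidation converts the primary alcohol into the C1 aldehyde under neutral conditions.

Step 13
Reactants: 22 seco aldehyde
Product: 24 (4R,5R,6S,8S)-8-(Boc-oxy)-13-(TBDPSO)-4,5-epoxy-1-hydroxygermacra-7(11),10(14)-dien-12,6-olide (both C1 epimers), via alkenylchromium 23 (not isolated)
Conditions: CrCl2 (excess), NiCl2 (cat.), degassed DMSO, rt, slow addition of 22 (high dilution)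
Reagents that add atoms: none
Why: Zerovalent nickel, formed from NiCl2 by CrCl2, inserts into the C10–Br bond and transmetalation to trivalent chromium gives the alkenylchromium 23, which adds to the C1 aldehyde. The closest known reaction type is the Nozaki–Hiyama–Kishi closure of medium rings from 2-halo-1-alkenes and aldehydes. The ten-membered carbocycle is closed in a 10-exo-trig mode at the C1 carbonyl. The new C1 carbinol centre is not controlled and need not be, since both epimers converge on the C1 ketone in step 16. The step needs chemoselectivity for the aldehyde over lactone, carbonate and epoxide, which the non-basic, oxophilic alkenylchromium secures (the C8 carbonate sits on a tetrasubstituted electron-poor alkene and should not be ionised by trace nickel). It also needs ring closure over oligomerisation, which high dilution and the turn imposed on the chain by the trans-epoxide and the planar butenolide should favour.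

Step 14
Reactants: 24 macrocyclic allylic alcohol with C8–OBoc
Product: 25 (4R,5R,6S,8S,10R)-13-(TBDPSO)-4,5-epoxy-1-hydroxy-14-iodogermacr-7(11)-en-12,6-olide 8,10-carbonate (both C1 epimers)
Conditions: IBr, toluene, −85 °C; aq. Na2S2O3 work-up
Reagents that add atoms: iodine monobromide IBr
Why: Iodocarbonate cyclisation: the iodonium ion of the C10=C14 alkene is opened at its tertiary carbon C10 by the carbonyl oxygen of the C8 carbonate with loss of the tert-butyl group, and because the six-membered carbonate can bridge C8 and C10 only on one face of the ten-membered ring, O10 is delivered cis to O8 and C10 is set (10R).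

Step 15
Reactants: 25 iodomethyl cyclic carbonate
Product: 26 (4R,5R,6S,8S,10R)-13-(TBDPSO)-4,5-epoxy-1-hydroxygermacr-7(11)-en-12,6-olide 8,10-carbonate (both C1 epimers)
Conditions: Bu3SnH, Et3B, air, toluene, rt
Reagents that add atoms: none
Why: Radical-chain reduction of the primary iodide at room temperature turns C14 into the methyl group without touching the epoxide, the lactone or the carbonate.

Step 16
Reactants: 26 cyclic carbonate with C1–OH
Product: 27 (4R,5R,6S,8S,10R)-13-(TBDPSO)-4,5-epoxy-1-oxogermacr-7(11)-en-12,6-olide 8,10-carbonate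
Conditions: Dess–Martin periodinane, NaHCO3, CH2Cl2, rt
Reagents that add atoms: none
Why: Dess–Martin oxidation of the secondary C1 alcohol erases its configuration and gives the C1 ketone, while O10 stays masked in the carbonate.

Step 17
Reactants: 27 ketone cyclic carbonate
Product: 28 (4R,5R,6S,8S,10R)-13-(TBDPSO)-4,5-epoxy-8,10-dihydroxy-1-oxogermacr-7(11)-en-12,6-olide
Conditions: K2CO3 (substoichiometric), MeOH, 0 °C, short contact
Reagents that add atoms: none
Why: Base-catalysed transesterification with methanol opens the cyclic carbonate to dimethyl carbonate and the 8,10-diol, low temperature and little base being chosen to spare the butenolide, the epoxide and the C6 centre.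

Step 18
Reactants: 28 8,10-diol; 29 angelic acid [(2Z)-2-methylbut-2-enoic acid]
Product: 31 (4R,5R,6S,8S,10R)-8-(Ang-oxy)-13-(TBDPSO)-4,5-epoxy-10-hydroxy-1-oxogermacr-7(11)-en-12,6-olide, via mixed anhydride 30 (not isolated)
Conditions: 29, 2,4,6-trichlorobenzoyl chloride, Et3N, toluene, rt; then 28, 80 °C
Reagents that add atoms: none
Why: Yamaguchi esterification run without DMAP: the mixed anhydride 30 acylates the secondary C8 hydroxyl in preference to the tertiary C10 hydroxyl, and leaving out nucleophilic catalysts should avoid Z-to-E isomerisation of the angelate.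

Step 19
Reactants: 31 8-angelate with C13–OTBDPS
Product: 32 (4R,5R,6S,8S,10R)-8-(Ang-oxy)-4,5-epoxy-10,13-dihydroxy-1-oxogermacr-7(11)-en-12,6-olide
Conditions: Bu4NF, AcOH (1:1), THF, 0 °C to rt
Reagents that add atoms: none
Why: Acetic-acid-buffered fluoride cleaves the TBDPS ether without base-induced damage to the butenolide, the epoxide or the α-ketol.

Step 20
Reactants: 32 10,13-diol
Product: 33 CNP0175424.2, (4R,5R,6S,8S,10R)-10,13-diacetoxy-8-(Ang-oxy)-4,5-epoxy-1-oxogermacr-7(11)-en-12,6-olide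
Conditions: Ac2O (excess), DMAP, Et3N, CH2Cl2, rt to 40 °C
Reagents that add atoms: acetic anhydride CC(=O)OC(C)=O
Why: DMAP-catalysed acetylation acylates the primary C13 hydroxyl and, more slowly, the tertiary C10 hydroxyl of the α-ketol to give the target.

**Compound list**

1 | tert-butyldimethyl(pent-4-yn-1-yloxy)silane | C#CCCCO[Si](C)(C)C(C)(C)C | starting material
2 | dimethyl[(1E)-5-(TBSO)-2-methylpent-1-en-1-yl]alane | C[Al](C)/C=C(\C)CCCO[Si](C)(C)C(C)(C)C | intermediate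
3 | lithium butyl[(1E)-5-(TBSO)-2-methylpent-1-en-1-yl]dimethylalanate | [Li+].CCCC[Al-](C)(C)/C=C(\C)CCCO[Si](C)(C)C(C)(C)C | intermediate
4 | (2E)-6-(TBSO)-3-methylhex-2-en-1-ol | OC/C=C(\C)CCCO[Si](C)(C)C(C)(C)C | intermediate
5 | (2E)-6-(TBSO)-3-methylhex-2-enal | O=C/C=C(\C)CCCO[Si](C)(C)C(C)(C)C | intermediate
6 | tert-butyldiphenyl(prop-2-yn-1-yloxy)silane | C#CCO[Si](c1ccccc1)(c1ccccc1)C(C)(C)C | starting material
7 | [3-(TBDPSO)prop-1-yn-1-yl](methyl)zinc | C[Zn]C#CCO[Si](c1ccccc1)(c1ccccc1)C(C)(C)C | intermediate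
8 | (4R,5E)-9-(TBSO)-1-(TBDPSO)-6-methylnon-5-en-2-yn-4-ol | CC(C)(C)[Si](C)(C)OCCC/C(C)=C/[C@@H](O)C#CCO[Si](c1ccccc1)(c1ccccc1)C(C)(C)C | intermediate
9 | (5R)-4-ethenyl-3-(TBDPSO-methyl)-5-[(1E)-5-(TBSO)-2-methylpent-1-en-1-yl]-2,5-dihydro-1,2-oxamagnesole (chelated alkenylmagnesium alkoxide) | CC(C)(C)[Si](C)(C)OCCC/C(C)=C/[C@H]1O[Mg]C(CO[Si](c2ccccc2)(c2ccccc2)C(C)(C)C)=C1C=C | intermediate
10 | (2Z,4R,5E)-9-(TBSO)-1-(TBDPSO)-3-ethenyl-2-iodo-6-methylnona-2,5-dien-4-ol | CC(C)(C)[Si](C)(C)OCCC/C(C)=C/[C@@H](O)/C(C=C)=C(\I)CO[Si](c1ccccc1)(c1ccccc1)C(C)(C)C | intermediate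
11 | (1S,2Z)-4-(TBDPSO)-2-ethenyl-3-iodo-1-[(2R,3R)-3-methyl-3-(3-TBSO-propyl)oxiran-2-yl]but-2-en-1-ol | CC(C)(C)[Si](C)(C)OCCC[C@@]1(C)O[C@@H]1[C@@H](O)/C(C=C)=C(\I)CO[Si](c1ccccc1)(c1ccccc1)C(C)(C)C | intermediate
12 | (5S)-3-(TBDPSO-methyl)-4-ethenyl-5-[(2R,3R)-3-methyl-3-(3-TBSO-propyl)oxiran-2-yl]furan-2(5H)-one | CC(C)(C)[Si](C)(C)OCCC[C@@]1(C)O[C@@H]1[C@H]1OC(=O)C(CO[Si](c2ccccc2)(c2ccccc2)C(C)(C)C)=C1C=C | intermediate
13 | secondary ozonide (1,2,4-trioxolane) of the vinyl group of 12 | CC(C)(C)[Si](C)(C)OCCC[C@@]1(C)O[C@@H]1[C@H]1OC(=O)C(CO[Si](c2ccccc2)(c2ccccc2)C(C)(C)C)=C1C1OCOO1 | intermediate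
14 | (2S)-4-(TBDPSO-methyl)-2-[(2R,3R)-3-methyl-3-(3-TBSO-propyl)oxiran-2-yl]-5-oxo-2,5-dihydrofuran-3-carbaldehyde | CC(C)(C)[Si](C)(C)OCCC[C@@]1(C)O[C@@H]1[C@H]1OC(=O)C(CO[Si](c2ccccc2)(c2ccccc2)C(C)(C)C)=C1C=O | intermediate
15 | 2,3-dibromoprop-1-ene | BrCC(Br)=C | starting material
16 | (2-bromoprop-2-en-1-yl)zinc bromide | Br[Zn]CC(Br)=C | intermediate
17 | tributyl(2-bromoprop-2-en-1-yl)stannane | CCCC[Sn](CCCC)(CCCC)CC(Br)=C | intermediate
18 | (4S,5S)-2-(2-bromoprop-2-en-1-yl)-4,5-diphenyl-1,3-ditosyl-1,3,2-diazaborolidine | C=C(Br)CB1N(S(=O)(=O)c2ccc(C)cc2)[C@@H](c2ccccc2)[C@H](c2ccccc2)N1S(=O)(=O)c1ccc(C)cc1 | intermediate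
19 | (5S)-4-[(1S)-3-bromo-1-hydroxybut-3-en-1-yl]-3-(TBDPSO-methyl)-5-[(2R,3R)-3-methyl-3-(3-TBSO-propyl)oxiran-2-yl]furan-2(5H)-one | CC(C)(C)[Si](C)(C)OCCC[C@@]1(C)O[C@@H]1[C@H]1OC(=O)C(CO[Si](c2ccccc2)(c2ccccc2)C(C)(C)C)=C1[C@@H](O)CC(Br)=C | intermediate
20 | tert-butyl carbonate of 19 at O8 | CC(C)(C)[Si](C)(C)OCCC[C@@]1(C)O[C@@H]1[C@H]1OC(=O)C(CO[Si](c2ccccc2)(c2ccccc2)C(C)(C)C)=C1[C@@H](OC(=O)OC(C)(C)C)CC(Br)=C | intermediate
21 | C1 primary alcohol from 20 | OCCC[C@@]1(C)O[C@@H]1[C@H]1OC(=O)C(CO[Si](c2ccccc2)(c2ccccc2)C(C)(C)C)=C1[C@@H](OC(=O)OC(C)(C)C)CC(Br)=C | intermediate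
22 | seco aldehyde (C1 aldehyde, C10 alkenyl bromide) | O=CCC[C@@]1(C)O[C@@H]1[C@H]1OC(=O)C(CO[Si](c2ccccc2)(c2ccccc2)C(C)(C)C)=C1[C@@H](OC(=O)OC(C)(C)C)CC(Br)=C | intermediate
23 | alkenylchromium dichloride from 22 (CrCl2 at C10) | O=CCC[C@@]1(C)O[C@@H]1[C@H]1OC(=O)C(CO[Si](c2ccccc2)(c2ccccc2)C(C)(C)C)=C1[C@@H](OC(=O)OC(C)(C)C)CC(=C)[Cr](Cl)Cl | intermediate
24 | (4R,5R,6S,8S)-8-(Boc-oxy)-13-(TBDPSO)-4,5-epoxy-1-hydroxygermacra-7(11),10(14)-dien-12,6-olide (both C1 epimers) | CC(C)(C)OC(=O)O[C@H]1CC(=C)C(O)CC[C@@]2(C)O[C@@H]2[C@H]2OC(=O)C(CO[Si](c3ccccc3)(c3ccccc3)C(C)(C)C)=C12 | intermediate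
25 | (4R,5R,6S,8S,10R)-13-(TBDPSO)-4,5-epoxy-1-hydroxy-14-iodogermacr-7(11)-en-12,6-olide 8,10-carbonate (both C1 epimers) | O=C1O[C@H]2C[C@@](CI)(O1)C(O)CC[C@@]3(C)O[C@@H]3[C@H]3OC(=O)C(CO[Si](c4ccccc4)(c4ccccc4)C(C)(C)C)=C23 | intermediate
26 | (4R,5R,6S,8S,10R)-13-(TBDPSO)-4,5-epoxy-1-hydroxygermacr-7(11)-en-12,6-olide 8,10-carbonate (both C1 epimers) | O=C1O[C@H]2C[C@@](C)(O1)C(O)CC[C@@]3(C)O[C@@H]3[C@H]3OC(=O)C(CO[Si](c4ccccc4)(c4ccccc4)C(C)(C)C)=C23 | intermediate
27 | (4R,5R,6S,8S,10R)-13-(TBDPSO)-4,5-epoxy-1-oxogermacr-7(11)-en-12,6-olide 8,10-carbonate | O=C1O[C@H]2C[C@@](C)(O1)C(=O)CC[C@@]3(C)O[C@@H]3[C@H]3OC(=O)C(CO[Si](c4ccccc4)(c4ccccc4)C(C)(C)C)=C23 | intermediate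
28 | (4R,5R,6S,8S,10R)-13-(TBDPSO)-4,5-epoxy-8,10-dihydroxy-1-oxogermacr-7(11)-en-12,6-olide | O[C@H]1C[C@@](C)(O)C(=O)CC[C@@]2(C)O[C@@H]2[C@H]2OC(=O)C(CO[Si](c3ccccc3)(c3ccccc3)C(C)(C)C)=C12 | intermediate
29 | angelic acid, (2Z)-2-methylbut-2-enoic acid | C/C=C(/C)C(=O)O | starting material
30 | (2Z)-2-methylbut-2-enoic 2,4,6-trichlorobenzoic anhydride | C/C=C(/C)C(=O)OC(=O)c1c(Cl)cc(Cl)cc1Cl | intermediate
31 | (4R,5R,6S,8S,10R)-8-(Ang-oxy)-13-(TBDPSO)-4,5-epoxy-10-hydroxy-1-oxogermacr-7(11)-en-12,6-olide | C/C=C(/C)C(=O)O[C@H]1C[C@@](C)(O)C(=O)CC[C@@]2(C)O[C@@H]2[C@H]2OC(=O)C(CO[Si](c3ccccc3)(c3ccccc3)C(C)(C)C)=C12 | intermediate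
32 | (4R,5R,6S,8S,10R)-8-(Ang-oxy)-4,5-epoxy-10,13-dihydroxy-1-oxogermacr-7(11)-en-12,6-olide | C/C=C(/C)C(=O)O[C@H]1C[C@@](C)(O)C(=O)CC[C@@]2(C)O[C@@H]2[C@H]2OC(=O)C(CO)=C12 | intermediate
33 | CNP0175424.2, (4R,5R,6S,8S,10R)-10,13-diacetoxy-8-(Ang-oxy)-4,5-epoxy-1-oxogermacr-7(11)-en-12,6-olide | C/C=C(/C)C(=O)O[C@H]1C[C@@](C)(OC(C)=O)C(=O)CC[C@@]2(C)O[C@@H]2[C@H]2OC(=O)C(COC(C)=O)=C12 | target

**Step count and risks**

Total step count: 20. Longest linear sequence: 19 steps (steps 1–7 and 9–20, from compound 1); step 8 is a one-step branch.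

Most likely to fail, step 13: the strained ten-membered transition state may be slow, so that the alkenylchromium is protonated or couples between molecules instead of closing the ring. The fallback sets out from aldehyde 14 and comes back at diol 28; it makes the same C1–C10 bond by a ketyl–carbonyl (pinacol) ring closure. (R)-Proline-catalysed aldol addition of acetone to 14 should give the (8S)-β-hydroxy methyl ketone F1. Boc2O with DMAP gives the C8 carbonate F2, Et3N·3HF frees the primary alcohol F3, and Dess–Martin oxidation gives the keto aldehyde F4. SmI2 in THF at −78 °C under high dilution reduces the aldehyde to its ketyl, which adds to the C10 ketone and closes the ring as the 1,10-diol F5 (the 10R epimer is the one wanted). Dess–Martin oxidation gives the ketol carbonate F6. K2CO3 in MeOH then removes the carbonate by way of cyclic carbonate 27, which only the epimer with O10 cis to O8 can form, and returns 28.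

Second, step 4: the alkenylmagnesium intermediate may lose the silyloxy group by β-elimination to an allene, or the carbometalation may take the wrong regiochemistry. The fallback sets out from enal 5 and comes back at butenolide 12; it builds the butenolide from a hydroxy ynoate by cuprate addition. Zinc–ProPhenol alkynylation of 5 with methyl propiolate gives the (4R)-hydroxy ynoate F7. mCPBA epoxidation, directed as in step 5, gives the epoxy ynoate F8. Syn addition of (CH2=CH)2CuLi at −78 °C, iodination of the alkenylcopper and lactonisation of the Z-hydroxy enoate give the 3-iodo-4-vinylbutenolide F9. Stille coupling with Bu3SnCH2OH (Pd(PPh3)4) gives the hydroxymethyl butenolide F10, and TBDPSCl with imidazole returns 12.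

Third, step 17: the base needed to open the cyclic carbonate may also deprotonate C6 of the butenolide or let the freed C8 alkoxide open the epoxide. The fallback sets out from carbinol 19 and comes back at angelate 31; it uses no carbonate and brings in O10 by radical hydration. Esterification of 19 with mixed anhydride 30 gives the C8 angelate F11, Et3N·3HF gives the primary alcohol F12, and Dess–Martin oxidation gives the aldehyde F13. The CrCl2/NiCl2 ring closure of step 13 gives the macrocyclic allylic alcohol F14, and Dess–Martin oxidation gives the exo-methylene ketone F15. Mukaiyama hydration of the enone (Mn(dpm)3 cat., PhSiH3, O2, then P(OEt)3) adds hydrogen to C14 and hydroxyl to C10 and returns 31; the C10 configuration then rests on the ring conformation.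

Further compounds
F1 | step 13 | (5S)-4-[(1S)-1-hydroxy-3-oxobutyl]-3-(TBDPSO-methyl)-5-[(2R,3R)-3-methyl-3-(3-TBSO-propyl)oxiran-2-yl]furan-2(5H)-one | CC(C)(C)[Si](C)(C)OCCC[C@@]1(C)O[C@@H]1[C@H]1OC(=O)C(CO[Si](c2ccccc2)(c2ccccc2)C(C)(C)C)=C1[C@@H](O)CC(C)=O
F2 | step 13 | tert-butyl carbonate of F1 at O8 | CC(C)(C)[Si](C)(C)OCCC[C@@]1(C)O[C@@H]1[C@H]1OC(=O)C(CO[Si](c2ccccc2)(c2ccccc2)C(C)(C)C)=C1[C@@H](OC(=O)OC(C)(C)C)CC(C)=O
F3 | step 13 | C1 primary alcohol from F2 | OCCC[C@@]1(C)O[C@@H]1[C@H]1OC(=O)C(CO[Si](c2ccccc2)(c2ccccc2)C(C)(C)C)=C1[C@@H](OC(=O)OC(C)(C)C)CC(C)=O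
F4 | step 13 | seco keto aldehyde (C1 aldehyde, C10 methyl ketone) | O=CCC[C@@]1(C)O[C@@H]1[C@H]1OC(=O)C(CO[Si](c2ccccc2)(c2ccccc2)C(C)(C)C)=C1[C@@H](OC(=O)OC(C)(C)C)CC(C)=O
F5 | step 13 | (4R,5R,6S,8S,10R)-8-(Boc-oxy)-13-(TBDPSO)-4,5-epoxy-1,10-dihydroxygermacr-7(11)-en-12,6-olide (both C1 epimers) | CC(C)(C)OC(=O)O[C@H]1C[C@@](C)(O)C(O)CC[C@@]2(C)O[C@@H]2[C@H]2OC(=O)C(CO[Si](c3ccccc3)(c3ccccc3)C(C)(C)C)=C12
F6 | step 13 | (4R,5R,6S,8S,10R)-8-(Boc-oxy)-13-(TBDPSO)-4,5-epoxy-10-hydroxy-1-oxogermacr-7(11)-en-12,6-olide | CC(C)(C)OC(=O)O[C@H]1C[C@@](C)(O)C(=O)CC[C@@]2(C)O[C@@H]2[C@H]2OC(=O)C(CO[Si](c3ccccc3)(c3ccccc3)C(C)(C)C)=C12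
F7 | step 4 | methyl (4R,5E)-9-(TBSO)-4-hydroxy-6-methylnon-5-en-2-ynoate | CC(C)(C)[Si](C)(C)OCCC/C(C)=C/[C@@H](O)C#CC(=O)OC
F8 | step 4 | methyl (4S)-4-hydroxy-4-[(2R,3R)-3-methyl-3-(3-TBSO-propyl)oxiran-2-yl]but-2-ynoate | CC(C)(C)[Si](C)(C)OCCC[C@@]1(C)O[C@@H]1[C@@H](O)C#CC(=O)OC
F9 | step 4 | (5S)-4-ethenyl-3-iodo-5-[(2R,3R)-3-methyl-3-(3-TBSO-propyl)oxiran-2-yl]furan-2(5H)-one | CC(C)(C)[Si](C)(C)OCCC[C@@]1(C)O[C@@H]1[C@H]1OC(=O)C(I)=C1C=C
F10 | step 4 | (5S)-4-ethenyl-3-(hydroxymethyl)-5-[(2R,3R)-3-methyl-3-(3-TBSO-propyl)oxiran-2-yl]furan-2(5H)-one | CC(C)(C)[Si](C)(C)OCCC[C@@]1(C)O[C@@H]1[C@H]1OC(=O)C(CO)=C1C=C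
F11 | step 17 | (2Z)-2-methylbut-2-enoate (angelate) of 19 at O8 | CC(C)(C)[Si](C)(C)OCCC[C@@]1(C)O[C@@H]1[C@H]1OC(=O)C(CO[Si](c2ccccc2)(c2ccccc2)C(C)(C)C)=C1[C@@H](OC(=O)/C(C)=C\C)CC(Br)=C
F12 | step 17 | C1 primary alcohol from F11 | OCCC[C@@]1(C)O[C@@H]1[C@H]1OC(=O)C(CO[Si](c2ccccc2)(c2ccccc2)C(C)(C)C)=C1[C@@H](OC(=O)/C(C)=C\C)CC(Br)=C
F13 | step 17 | seco aldehyde with C8 angelate and C10 alkenyl bromide | O=CCC[C@@]1(C)O[C@@H]1[C@H]1OC(=O)C(CO[Si](c2ccccc2)(c2ccccc2)C(C)(C)C)=C1[C@@H](OC(=O)/C(C)=C\C)CC(Br)=C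
F14 | step 17 | (4R,5R,6S,8S)-8-(Ang-oxy)-13-(TBDPSO)-4,5-epoxy-1-hydroxygermacra-7(11),10(14)-dien-12,6-olide (both C1 epimers) | C/C=C(/C)C(=O)O[C@H]1CC(=C)C(O)CC[C@@]2(C)O[C@@H]2[C@H]2OC(=O)C(CO[Si](c3ccccc3)(c3ccccc3)C(C)(C)C)=C12
F15 | step 17 | (4R,5R,6S,8S)-8-(Ang-oxy)-13-(TBDPSO)-4,5-epoxy-1-oxogermacra-7(11),10(14)-dien-12,6-olide | C/C=C(/C)C(=O)O[C@H]1CC(=C)C(=O)CC[C@@]2(C)O[C@@H]2[C@H]2OC(=O)C(CO[Si](c3ccccc3)(c3ccccc3)C(C)(C)C)=C12
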